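The ten-membered carbocycle (C1–C10) is disconnected at C9–C10. The key step exploits that C9 is a methylene flanked by the C8 carbinol and the olefinic carbon C10: a primary C9 radical, released by decarboxylation of a β-silyloxy acid activated as its N-hydroxyphthalimide ester, is coupled at nickel to a (Z)-C10 iodoalkene, closing the carbocycle and fixing the C1=C10 geometry in one operation without β-elimination of the C8 oxygen. The precursor is a trans-disubstituted γ-lactone (O–C6–C7–C11–C12): C6 carries the C4–C5 oxirane with the iodoalkene chain, C7 the (8R)-silyloxy acid arm. Its stereocentres come from a Sharpless epoxidation, an Evans aldol and a Brown allylation.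

Key step: step 18

Remark: germacranolide numbering is used (carbocycle C1–C10, lactone carbons C11 and C12, exocyclic C13, C14 on C10, C15 on C4); ether 2 and the allylborane solution of step 10 are assumed to be purchasable.

Abbreviations: TBDPS = tert-butyldiphenylsilyl, TES = triethylsilyl, TBS = tert-butyldimethylsilyl, PMB = 4-methoxybenzyl. "Ox-X" = the (2R,3S)-3-(TBDPS-oxymethyl)oxiran-2-yl group (ring C2 = C5, ring C3 = C4) carrying on ring C3 the chain X, where PMB = 3-(PMB-oxy)propyl, OH = 3-hydroxypropyl, CHO = 3-oxopropyl and I = (Z)-4-iodopent-3-enyl.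

Step 1
Reactants: 1 propargyl alcohol; 2 1-(3-bromopropoxymethyl)-4-methoxybenzene
Product: 5 (Z)-3-iodo-2-[3-(PMB-oxy)propyl]prop-2-en-1-ol, via Grignard reagent 3 (not isolated), via alkenylmagnesium alkoxide 4 (not isolated)
Conditions: 2, Mg, THF, 35 °C; then 1, CuI (10 mol %), THF/Et2O, −10 °C → rt; then I2, −20 → 0 °C
Reagents that add atoms: iodine, II
Why: Copper-catalysed anti-carbomagnesiation of the magnesium propargyl alkoxide puts the alkyl group on the internal carbon and magnesium on the terminal carbon cis to CH2O (chelate), and iodinolysis with retention gives the Z-iodide, which fixes C15 cis to the future C6 across C4=C5.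

Step 2
Reactants: 5 (Z)-iodo allylic alcohol
Product: 6 TBDPS ether of 5
Conditions: TBDPSCl, imidazole, CH2Cl2, rt
Reagents that add atoms: tert-butyl(chloro)diphenylsilane, CC(C)(C)[Si](Cl)(c1ccccc1)c1ccccc1
Why: Standard silylation of a primary alcohol, which installs the C15 protecting group that is kept to the last step.

Step 3
Reactants: 6 TBDPS ether
Product: 8 (Z)-4-(TBDPS-oxy)-3-[3-(PMB-oxy)propyl]but-2-en-1-ol, via alkenyllithium 7 (not isolated)
Conditions: t-BuLi (2.1 equiv), Et2O, −78 °C; then (CH2O)n, −78 °C → rt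
Reagents that add atoms: formaldehyde (from paraformaldehyde), C=O
Why: Iodine–lithium exchange with retention of alkene geometry followed by hydroxymethylation introduces C6, while the low temperature, ether solvent and bulky silyl group suppress 1,4 oxygen-to-carbon silyl migration.

Step 4
Reactants: 8 allylic alcohol
Product: 9 [(2R,3S)-3-(TBDPS-oxymethyl)-3-[3-(PMB-oxy)propyl]oxiran-2-yl]methanol
Conditions: Ti(OiPr)4 (20 mol %), D-(−)-diethyl tartrate (24 mol %), t-BuOOH, 4 Å molecular sieves, CH2Cl2, −20 °C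
Reagents that add atoms: tert-butyl hydroperoxide, CC(C)(C)OO
Why: Katsuki–Sharpless asymmetric epoxidation of a primary allylic alcohol, in which the D-(−)-tartrate titanium complex delivers oxygen to the face that gives the (2R)-carbinol-bearing oxirane carbon, so that C5 (R) and C4 (S) are set stereospecifically from the Z-alkene.

Step 5
Reactants: 9 epoxy alcohol
Product: 10 (2S,3S)-3-(TBDPS-oxymethyl)-3-[3-(PMB-oxy)propyl]oxirane-2-carbaldehyde
Conditions: Dess–Martin periodinane, pyridine, CH2Cl2, 0 °C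
Reagents that add atoms: none
Why: Dess–Martin oxidation of a primary alcohol to the aldehyde under buffered conditions that leave the oxirane and its configuration untouched.

Step 6
Reactants: 11 (S)-4-benzyl-1,3-oxazolidin-2-one; 12 methyl 4-chloro-4-oxobutanoate
Product: 14 methyl 4-[(4S)-4-benzyl-2-oxo-1,3-oxazolidin-3-yl]-4-oxobutanoate, via lithium oxazolidinide 13 (not isolated)
Conditions: n-BuLi, THF, −78 °C; then 12, −78 → 0 °C
Reagents that add atoms: none
Why: N-acylation of the lithiated oxazolidinone by an acid chloride, the standard preparation of an Evans imide.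

Step 7
Reactants: 14 succinate imide; 10 epoxy aldehyde
Product: 17 (4S)-4-benzyl-3-[(2S,3S)-2-(Ox-PMB)-5-oxooxolane-3-carbonyl]-1,3-oxazolidin-2-one, via boron enolate 15 (not isolated), via aldol adduct 16 (not isolated)
Conditions: 14, Bu2BOTf, iPr2NEt, CH2Cl2, −78 → 0 °C; 10, −78 → 0 °C; pH 7 buffer, MeOH, H2O2, 0 °C; then PPTS (cat.), CH2Cl2, rt
Reagents that add atoms: none
Why: Evans syn-aldol reaction in which the Z-boron enolate adds through a chair (Zimmerman–Traxler) transition state on the enolate face away from the benzyl group, setting C6 and C7 under reagent control, after which the γ-hydroxy methyl ester lactonises to the trans lactone.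

Step 8
Reactants: 17 lactone imide
Product: 18 S-ethyl (2S,3S)-2-(Ox-PMB)-5-oxooxolane-3-carbothioate
Conditions: EtSH, n-BuLi, THF, 0 °C
Reagents that add atoms: ethanethiol, CCS
Why: Transthioesterification of the N-acyloxazolidinone by lithium ethanethiolate, which attacks the activated exocyclic imide carbonyl selectively and releases the auxiliary while lactone and oxirane are not attacked at 0 °C.

Step 9
Reactants: 18 thioester
Product: 19 (2S,3S)-2-(Ox-PMB)-5-oxooxolane-3-carbaldehyde (C8 aldehyde)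
Conditions: Et3SiH, Pd/C (10 wt %), acetone, rt
Reagents that add atoms: none
Why: Fukuyama reduction, in which the thioester adds oxidatively to zerovalent palladium and the acylpalladium is reduced by the silane to the aldehyde without over-reduction of lactone, oxirane or PMB ether.

Step 10
Reactants: 19 C8 aldehyde
Product: 20 (4R,5S)-4-[(1R)-1-hydroxybut-3-enyl]-5-(Ox-PMB)oxolan-2-one
Conditions: B-allylbis(isopinocampheyl)borane of the (−)-α-pinene series (prepared from (+)-Ipc2BOMe), Et2O, −78 °C; then pH 7 buffer, MeOH, H2O2, 0 °C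
Reagents that add atoms: B-allylbis(isopinocampheyl)borane from (−)-α-pinene, C=CCB([C@H]1C[C@H]2C[C@@H]([C@@H]1C)C2(C)C)[C@H]1C[C@H]2C[C@@H]([C@@H]1C)C2(C)C
Why: Brown allylboration through a closed six-membered transition state, in which the reagent of the (−)-α-pinene series adds to the Re face of the C8 aldehyde under reagent control to give the 8R alcohol, under neutral low-temperature conditions that avoid epimerisation at C7 and β-elimination of the lactone oxygen.

Step 11
Reactants: 20 homoallylic alcohol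
Product: 21 (4S,5S)-4-[(1R)-1-(TES-oxy)but-3-enyl]-5-(Ox-PMB)oxolan-2-one
Conditions: TESCl, imidazole, CH2Cl2, 0 °C
Reagents that add atoms: chlorotriethylsilane, CC[Si](Cl)(CC)CC
Why: Silylation of the secondary alcohol, carried out at once so that the free C8 hydroxyl cannot translactonise onto C12.

Step 12
Reactants: 21 TES ether
Product: 22 (4S,5S)-4-[(1R)-1-(TES-oxy)but-3-enyl]-5-(Ox-OH)oxolan-2-one
Conditions: DDQ, CH2Cl2/pH 7 buffer, 0 °C
Reagents that add atoms: none
Why: Oxidative cleavage of the PMB ether by DDQ (benzylic hydride abstraction, then hydrolysis of the oxocarbenium ion) at neutral pH, under which silyl ethers, oxirane and the terminal alkene are inert.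

Step 13
Reactants: 22 primary alcohol
Product: 23 (4S,5S)-4-[(1R)-1-(TES-oxy)but-3-enyl]-5-(Ox-CHO)oxolan-2-one (C1 aldehyde)
Conditions: Dess–Martin periodinane, pyridine, CH2Cl2, 0 °C
Reagents that add atoms: none
Why: Dess–Martin oxidation of the primary alcohol to the C1 aldehyde under buffered conditions.

Step 14
Reactants: 23 C1 aldehyde; 24 ethyltriphenylphosphonium iodide
Product: 28 (4S,5S)-4-[(1R)-1-(TES-oxy)but-3-enyl]-5-(Ox-I)oxolan-2-one, via ethylidene ylide 25 (not isolated), via iodoethylphosphonium iodide 26 (not isolated), via iodoethylidene ylide 27 (not isolated)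
Conditions: 24, n-BuLi, THF, rt; I2, −78 °C; NaN(SiMe3)2, −20 °C; then 23, −78 → −20 °C
Reagents that add atoms: iodine, II
Why: Stork–Zhao olefination, a kinetically controlled Wittig reaction of the α-iodo ylide that gives the (Z)-2-iodoalk-2-ene with iodine cis to C2 and thereby sets the C1=C10 geometry.

Step 15
Reactants: 28 iodoalkene
Product: 29 (3R)-3-[(2S,3S)-2-(Ox-I)-5-oxooxolan-3-yl]-3-(TES-oxy)propanal
Conditions: OsO4 (2 mol %), NaIO4, 2,6-lutidine, dioxane/H2O, rt
Reagents that add atoms: osmium tetroxide, O=[Os](=O)(=O)=O; sodium periodate, [Na+].[O-]I(=O)(=O)=O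
Why: Lemieux–Johnson cleavage, in which osmylation is selective for the monosubstituted terminal alkene because the trisubstituted iodoalkene is hindered and electron-poor, and periodate cleaves the diol to the aldehyde.

Step 16
Reactants: 29 aldehyde
Product: 30 (3R)-3-[(2S,3S)-2-(Ox-I)-5-oxooxolan-3-yl]-3-(TES-oxy)propanoic acid
Conditions: NaClO2, NaH2PO4, 2-methylbut-2-ene, t-BuOH/H2O, 0 °C → rt
Reagents that add atoms: sodium chlorite, [Na+].[O-]Cl=O
Why: Pinnick oxidation by chlorous acid at buffered pH, with 2-methylbut-2-ene trapping hypochlorous acid so that the iodoalkene, the silyl ethers and the β-silyloxy group are untouched.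

Step 17
Reactants: 30 acid
Product: 31 1,3-dioxoisoindolin-2-yl (3R)-3-[(2S,3S)-2-(Ox-I)-5-oxooxolan-3-yl]-3-(TES-oxy)propanoate (redox-active ester, the precursor)
Conditions: N-hydroxyphthalimide, N,N'-diisopropylcarbodiimide, DMAP (5 mol %), CH2Cl2, 0 °C → rt
Reagents that add atoms: N-hydroxyphthalimide, O=C1N(O)C(=O)c2ccccc12
Why: Carbodiimide (Steglich-type) esterification of the acid with N-hydroxyphthalimide through the O-acylisourea.

Step 18
Reactants: 31 redox-active ester
Product: 32 (4S,5R,6S,7S,8R)-8-(TES-oxy)-15-(TBDPS-oxy)-4,5-epoxygermacr-1(10)Z-en-6,12-olide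
Conditions: NiCl2·glyme (20 mol %), 2,2'-bipyridine (24 mol %), LiCl, DMF, Mg anode, carbon-foam cathode carrying electrodeposited Ag nanoparticles, constant current, rt; 31 added by syringe pump (≤2 mM)
Reagents that add atoms: none
Why: Proposed new method: cathodically generated low-valent nickel (zerovalent or monovalent, bipyridine-ligated) inserts into the C10–I bond with retention of the Z geometry, while the N-acyloxyphthalimide accepts an electron, loses phthalimide anion and CO2 and releases the primary C9 radical, which is captured by the alkenylnickel to give a trivalent alkyl(alkenyl)nickel species that reductively eliminates the C9–C10 bond; the closest known reaction type is the intermolecular nickel-electrocatalytic decarboxylative alkenylation of redox-active esters with alkenyl halides. The ten-membered ring closes by intramolecular radical capture at nickel followed by sp3–sp2 reductive elimination, an endocyclic closure in which both alkene carbons become ring members and no radical adds to the alkene. No stereocentre is created, and the C1=C10 geometry is inherited from the iodoalkene because the alkenylnickel intermediate is configurationally stable. The step needs ring closure to outrun reduction, dimerisation and 1,5-hydrogen transfer of the radical, which is secured by slow addition at high dilution, by the trans-lactone and the trisubstituted oxirane acting as turn elements that bring C9 near C10, and by the Z-iodoalkene already having the cis geometry of the ring olefin. A radical at C9 is chosen because it tolerates the β-silyloxy group at C8, which an organozinc or organoboron centre at C9 would expel.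

Step 19
Reactants: 32 macrocyclic lactone
Product: 36 (4S,5R,6S,7S,8R)-8-(TES-oxy)-15-(TBDPS-oxy)-4,5-epoxygermacra-1(10)Z,11(13)-dien-6,12-olide, via lithium enolate 33 (not isolated), via Mannich base 34 (not isolated), via ammonium iodide 35 (not isolated)
Conditions: LiN(SiMe3)2, THF, −78 °C; Eschenmoser's salt, −78 → 0 °C; then MeI, MeOH, rt; then NaHCO3 (aq.), CH2Cl2, rt
Reagents that add atoms: N,N-dimethylmethyleneiminium iodide (Eschenmoser's salt), C=[N+](C)C.[I-]
Why: Lithium enolate Mannich reaction on the C11 face anti to the C7 substituent, exhaustive N-methylation and base-induced (Hofmann-type) β-elimination give the exocyclic C11=C13 alkene, so the transient C11 centre (expected 11R) is of no consequence.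

Step 20
Reactants: 36 α-methylene lactone
Product: 37 (4S,5R,6S,7R,8R)-8-hydroxy-15-(TBDPS-oxy)-4,5-epoxygermacra-1(10)Z,11(13)-dien-6,12-olide
Conditions: HF·pyridine, pyridine, THF, 0 °C
Reagents that add atoms: none
Why: Buffered fluoride cleavage removes the secondary TES ether much faster than the primary TBDPS ether and spares the oxirane.

Step 21
Reactants: 38 (tert-butyldimethylsilyloxy)acetaldehyde; 39 ethyl 2-(triphenylphosphoranylidene)propanoate
Product: 40 ethyl (E)-4-(TBS-oxy)-2-methylbut-2-enoate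
Conditions: CH2Cl2, rt
Reagents that add atoms: none
Why: Wittig reaction of a stabilised α-methyl ylide with an aldehyde, which gives the E-trisubstituted enoate.

Step 22
Reactants: 40 ethyl ester
Product: 41 (E)-4-(TBS-oxy)-2-methylbut-2-enoic acid
Conditions: LiOH, THF/MeOH/H2O, rt; then 1 M HCl to pH 4, 0 °C
Reagents that add atoms: lithium hydroxide, [Li+].[OH-]
Why: Saponification of the ethyl ester, which the primary TBS ether survives under mild aqueous base and brief acidification.

Step 23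
Reactants: 37 C8 alcohol; 41 protected 4-hydroxytiglic acid
Product: 43 (4S,5R,6S,7R,8R)-8-[(E)-4-(TBS-oxy)-2-methylbut-2-enoyloxy]-15-(TBDPS-oxy)-4,5-epoxygermacra-1(10)Z,11(13)-dien-6,12-olide, via mixed anhydride 42 (not isolated)
Conditions: 41, 2,4,6-trichlorobenzoyl chloride, Et3N, toluene, rt; then 37, DMAP, rt
Reagents that add atoms: none
Why: Yamaguchi esterification, in which DMAP attacks the less hindered acyl group of the mixed anhydride and the acylpyridinium acylates the hindered secondary C8 alcohol without loss of the E geometry.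

Step 24
Reactants: 43 bis-silyl ether
Product: 44 target, (4S,5R,6S,7R,8R)-15-hydroxy-8-[(E)-4-hydroxy-2-methylbut-2-enoyloxy]-4,5-epoxygermacra-1(10)Z,11(13)-dien-6,12-olide
Conditions: Bu4NF, AcOH (1:1), THF, 0 °C → rt
Reagents that add atoms: none
Why: Fluoride cleaves both silyl ethers, and acetic acid buffering keeps the medium non-basic so that the freed epoxy alcohol does not undergo Payne rearrangement and the ester and methylene lactone are not attacked.

Compound list

1 | propargyl alcohol | C#CCO | starting material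
2 | 1-(3-bromopropoxymethyl)-4-methoxybenzene | COc1ccc(COCCCBr)cc1 | starting material
3 | [3-(PMB-oxy)propyl]magnesium bromide | COc1ccc(COCCC[Mg]Br)cc1 | intermediate (not isolated)
4 | bromomagnesium (Z)-3-(bromomagnesio)-2-[3-(PMB-oxy)propyl]prop-2-en-1-olate, Mg cis to CH2O | Br[Mg]/C=C(\CO[Mg]Br)CCCOCc1ccc(OC)cc1 | intermediate (not isolated)
5 | (Z)-3-iodo-2-[3-(PMB-oxy)propyl]prop-2-en-1-ol | I/C=C(\CO)CCCOCc1ccc(OC)cc1 | intermediate
6 | TBDPS ether of 5 | I/C=C(\CO[Si](c1ccccc1)(c1ccccc1)C(C)(C)C)CCCOCc1ccc(OC)cc1 | intermediate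
7 | alkenyllithium from 6 (Li in place of I, geometry retained) | [Li]/C=C(\CO[Si](c1ccccc1)(c1ccccc1)C(C)(C)C)CCCOCc1ccc(OC)cc1 | intermediate (not isolated)
8 | (Z)-4-(TBDPS-oxy)-3-[3-(PMB-oxy)propyl]but-2-en-1-ol | OC/C=C(\CO[Si](c1ccccc1)(c1ccccc1)C(C)(C)C)CCCOCc1ccc(OC)cc1 | intermediate
9 | [(2R,3S)-3-(TBDPS-oxymethyl)-3-[3-(PMB-oxy)propyl]oxiran-2-yl]methanol | OC[C@H]1O[C@]1(CO[Si](c1ccccc1)(c1ccccc1)C(C)(C)C)CCCOCc1ccc(OC)cc1 | intermediate
10 | (2S,3S)-3-(TBDPS-oxymethyl)-3-[3-(PMB-oxy)propyl]oxirane-2-carbaldehyde | O=C[C@H]1O[C@]1(CO[Si](c1ccccc1)(c1ccccc1)C(C)(C)C)CCCOCc1ccc(OC)cc1 | intermediate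
11 | (S)-4-benzyl-1,3-oxazolidin-2-one | O=C1OC[C@H](Cc2ccccc2)N1 | starting material
12 | methyl 4-chloro-4-oxobutanoate | COC(=O)CCC(Cl)=O | starting material
13 | lithium salt of 11 (N-lithio) | [Li]N1[C@@H](Cc2ccccc2)COC1=O | intermediate (not isolated)
14 | methyl 4-[(4S)-4-benzyl-2-oxo-1,3-oxazolidin-3-yl]-4-oxobutanoate | COC(=O)CCC(=O)N1[C@@H](Cc2ccccc2)COC1=O | intermediate
15 | (Z)-dibutylboron enolate of 14 | CCCCB(CCCC)O/C(=C\CC(=O)OC)N1[C@@H](Cc2ccccc2)COC1=O | intermediate (not isolated)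
16 | methyl (3S,4S)-3-[(4S)-4-benzyl-2-oxo-1,3-oxazolidine-3-carbonyl]-4-hydroxy-4-(Ox-PMB)butanoate (syn-aldol adduct) | COC(=O)C[C@H](C(=O)N1[C@@H](Cc2ccccc2)COC1=O)[C@H](O)[C@H]1O[C@]1(CO[Si](c1ccccc1)(c1ccccc1)C(C)(C)C)CCCOCc1ccc(OC)cc1 | intermediate (not isolated)
17 | (4S)-4-benzyl-3-[(2S,3S)-2-(Ox-PMB)-5-oxooxolane-3-carbonyl]-1,3-oxazolidin-2-one (trans lactone) | O=C(N1[C@@H](Cc2ccccc2)COC1=O)[C@H]1CC(=O)O[C@@H]1[C@H]1O[C@]1(CO[Si](c1ccccc1)(c1ccccc1)C(C)(C)C)CCCOCc1ccc(OC)cc1 | intermediate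
18 | S-ethyl (2S,3S)-2-(Ox-PMB)-5-oxooxolane-3-carbothioate | CCSC(=O)[C@H]1CC(=O)O[C@@H]1[C@H]1O[C@]1(CO[Si](c1ccccc1)(c1ccccc1)C(C)(C)C)CCCOCc1ccc(OC)cc1 | intermediate
19 | (2S,3S)-2-(Ox-PMB)-5-oxooxolane-3-carbaldehyde | O=C[C@H]1CC(=O)O[C@@H]1[C@H]1O[C@]1(CO[Si](c1ccccc1)(c1ccccc1)C(C)(C)C)CCCOCc1ccc(OC)cc1 | intermediate
20 | (4R,5S)-4-[(1R)-1-hydroxybut-3-enyl]-5-(Ox-PMB)oxolan-2-one | C=CC[C@@H](O)[C@H]1CC(=O)O[C@@H]1[C@H]1O[C@]1(CO[Si](c1ccccc1)(c1ccccc1)C(C)(C)C)CCCOCc1ccc(OC)cc1 | intermediate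
21 | (4S,5S)-4-[(1R)-1-(TES-oxy)but-3-enyl]-5-(Ox-PMB)oxolan-2-one | C=CC[C@@H](O[Si](CC)(CC)CC)[C@H]1CC(=O)O[C@@H]1[C@H]1O[C@]1(CO[Si](c1ccccc1)(c1ccccc1)C(C)(C)C)CCCOCc1ccc(OC)cc1 | intermediate
22 | (4S,5S)-4-[(1R)-1-(TES-oxy)but-3-enyl]-5-(Ox-OH)oxolan-2-one | C=CC[C@@H](O[Si](CC)(CC)CC)[C@H]1CC(=O)O[C@@H]1[C@H]1O[C@]1(CO[Si](c1ccccc1)(c1ccccc1)C(C)(C)C)CCCO | intermediate
23 | (4S,5S)-4-[(1R)-1-(TES-oxy)but-3-enyl]-5-(Ox-CHO)oxolan-2-one | C=CC[C@@H](O[Si](CC)(CC)CC)[C@H]1CC(=O)O[C@@H]1[C@H]1O[C@]1(CO[Si](c1ccccc1)(c1ccccc1)C(C)(C)C)CCC=O | intermediate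
24 | ethyltriphenylphosphonium iodide | CC[P+](c1ccccc1)(c1ccccc1)c1ccccc1.[I-] | starting material
25 | ethylidenetriphenylphosphorane | CC=P(c1ccccc1)(c1ccccc1)c1ccccc1 | intermediate (not isolated)
26 | (1-iodoethyl)triphenylphosphonium iodide | CC(I)[P+](c1ccccc1)(c1ccccc1)c1ccccc1.[I-] | intermediate (not isolated)
27 | (1-iodoethylidene)triphenylphosphorane | CC(I)=P(c1ccccc1)(c1ccccc1)c1ccccc1 | intermediate (not isolated)
28 | (4S,5S)-4-[(1R)-1-(TES-oxy)but-3-enyl]-5-(Ox-I)oxolan-2-one | C=CC[C@@H](O[Si](CC)(CC)CC)[C@H]1CC(=O)O[C@@H]1[C@H]1O[C@]1(CO[Si](c1ccccc1)(c1ccccc1)C(C)(C)C)CC/C=C(C)\I | intermediate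
29 | (3R)-3-[(2S,3S)-2-(Ox-I)-5-oxooxolan-3-yl]-3-(TES-oxy)propanal | O=CC[C@@H](O[Si](CC)(CC)CC)[C@H]1CC(=O)O[C@@H]1[C@H]1O[C@]1(CO[Si](c1ccccc1)(c1ccccc1)C(C)(C)C)CC/C=C(C)\I | intermediate
30 | (3R)-3-[(2S,3S)-2-(Ox-I)-5-oxooxolan-3-yl]-3-(TES-oxy)propanoic acid | OC(=O)C[C@@H](O[Si](CC)(CC)CC)[C@H]1CC(=O)O[C@@H]1[C@H]1O[C@]1(CO[Si](c1ccccc1)(c1ccccc1)C(C)(C)C)CC/C=C(C)\I | intermediate
31 | 1,3-dioxoisoindolin-2-yl ester of 30 (precursor of the key step) | O=C(C[C@@H](O[Si](CC)(CC)CC)[C@H]1CC(=O)O[C@@H]1[C@H]1O[C@]1(CO[Si](c2ccccc2)(c2ccccc2)C(C)(C)C)CC/C=C(C)\I)ON1C(=O)c2ccccc2C1=O | intermediate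
32 | (4S,5R,6S,7S,8R)-8-(TES-oxy)-15-(TBDPS-oxy)-4,5-epoxygermacr-1(10)Z-en-6,12-olide (product of the key step) | O=C1O[C@H]2[C@H](C1)[C@H](O[Si](CC)(CC)CC)C/C(C)=C\CC[C@@]1(CO[Si](c3ccccc3)(c3ccccc3)C(C)(C)C)O[C@H]21 | intermediate
33 | lithium enolate of 32 (C11=C12–OLi) | [Li]OC=1O[C@H]2[C@H](C=1)[C@H](O[Si](CC)(CC)CC)C/C(C)=C\CC[C@@]1(CO[Si](c3ccccc3)(c3ccccc3)C(C)(C)C)O[C@H]21 | intermediate (not isolated)
34 | (11R)-13-(dimethylamino) derivative of 32 (Mannich base, CH2NMe2 trans to C8) | CN(C)C[C@@H]1C(=O)O[C@H]2[C@H]1[C@H](O[Si](CC)(CC)CC)C/C(C)=C\CC[C@@]1(CO[Si](c3ccccc3)(c3ccccc3)C(C)(C)C)O[C@H]21 | intermediate (not isolated)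
35 | trimethylammonium iodide of 34 | C[N+](C)(C)C[C@@H]1C(=O)O[C@H]2[C@H]1[C@H](O[Si](CC)(CC)CC)C/C(C)=C\CC[C@@]1(CO[Si](c3ccccc3)(c3ccccc3)C(C)(C)C)O[C@H]21.[I-] | intermediate (not isolated)
36 | (4S,5R,6S,7S,8R)-8-(TES-oxy)-15-(TBDPS-oxy)-4,5-epoxygermacra-1(10)Z,11(13)-dien-6,12-olide | C=C1C(=O)O[C@H]2[C@H]1[C@H](O[Si](CC)(CC)CC)C/C(C)=C\CC[C@@]1(CO[Si](c3ccccc3)(c3ccccc3)C(C)(C)C)O[C@H]21 | intermediate
37 | (4S,5R,6S,7R,8R)-8-hydroxy-15-(TBDPS-oxy)-4,5-epoxygermacra-1(10)Z,11(13)-dien-6,12-olide | C=C1C(=O)O[C@H]2[C@H]1[C@H](O)C/C(C)=C\CC[C@@]1(CO[Si](c3ccccc3)(c3ccccc3)C(C)(C)C)O[C@H]21 | intermediate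
38 | (tert-butyldimethylsilyloxy)acetaldehyde | CC(C)(C)[Si](C)(C)OCC=O | starting material
39 | ethyl 2-(triphenylphosphoranylidene)propanoate | CCOC(=O)C(C)=P(c1ccccc1)(c1ccccc1)c1ccccc1 | starting material
40 | ethyl (E)-4-(TBS-oxy)-2-methylbut-2-enoate | CCOC(=O)/C(C)=C/CO[Si](C)(C)C(C)(C)C | intermediate
41 | (E)-4-(TBS-oxy)-2-methylbut-2-enoic acid | OC(=O)/C(C)=C/CO[Si](C)(C)C(C)(C)C | intermediate
42 | mixed anhydride of 41 with 2,4,6-trichlorobenzoic acid | O=C(OC(=O)c1c(Cl)cc(Cl)cc1Cl)/C(C)=C/CO[Si](C)(C)C(C)(C)C | intermediate (not isolated)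
43 | 8-O-[(E)-4-(TBS-oxy)-2-methylbut-2-enoyl] ester of 37 | C=C1C(=O)O[C@H]2[C@H]1[C@H](OC(=O)/C(C)=C/CO[Si](C)(C)C(C)(C)C)C/C(C)=C\CC[C@@]1(CO[Si](c3ccccc3)(c3ccccc3)C(C)(C)C)O[C@H]21 | intermediate
44 | CNP0187639.2, (4S,5R,6S,7R,8R)-15-hydroxy-8-[(E)-4-hydroxy-2-methylbut-2-enoyloxy]-4,5-epoxygermacra-1(10)Z,11(13)-dien-6,12-olide | C=C1C(=O)O[C@H]2[C@H]1[C@H](OC(=O)/C(C)=C/CO)C/C(C)=C\CC[C@@]1(CO)O[C@H]21 | target

Total step count: 24 (21 in the main line, one for imide 14, two for acid 41). Longest linear sequence: 21 steps (1–5, 7–20, 23, 24).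

Steps most likely to fail

1. Step 18 (proposed new method). The C9 radical may be reduced, dimerise or abstract hydrogen intramolecularly before it is captured, and the reducing nickel/magnesium iodide medium may open the oxirane. Fallback with known chemistry, closing C1=C10 by ring-closing metathesis instead of C9–C10: it sets out from aldehyde 19. Brown methallylation with the B-(2-methylallyl) reagent of the (−)-α-pinene series should give the (8R)-methallyl carbinol F1. TESCl/imidazole gives its TES ether F2, DDQ at pH 7 gives the primary alcohol F3, and Dess–Martin oxidation gives the aldehyde F4. Wittig methylenation (Ph3P=CH2) gives the diene F5. Ring-closing metathesis with the second-generation Hoveyda–Grubbs catalyst in hot dilute toluene should then close the trisubstituted C1=C10 alkene with loss of ethene; the cis ring olefin is expected to be favoured in this trans-fused ten-membered ring. The fallback returns to the route at 32.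

2. Step 10. Facial selectivity may be poor because the reagent has to override the intrinsic bias of the α-branched, β-acyloxy aldehyde, and the aldehyde may epimerise or eliminate. Fallback, correcting C8 by inversion instead of setting it directly: it sets out from 19. Allylation with the enantiomeric reagent of the (+)-α-pinene series (or with allylboronic acid pinacol ester if the substrate bias dominates) should give the (8S)-homoallylic alcohol F6. Mitsunobu reaction with chloroacetic acid (PPh3, diisopropyl azodicarboxylate) inverts C8 and gives the (8R)-chloroacetate F7, and thiourea with NaHCO3 in ethanol removes the chloroacetyl group under near-neutral conditions. The fallback returns to the route at 20.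

3. Step 7. The epoxy aldehyde may suffer Lewis-acid opening or decomposition, and double stereodifferentiation may be mismatched because the required C5/C6 relationship is the anti-Felkin one, which would erode syn selectivity. Fallback, aldol first and epoxidation second: it sets out from 8. Dess–Martin oxidation gives the (Z)-enal F8, and the same Evans aldol with 14 gives the allylic aldol adduct F9, which is kept as the crude open hydroxy ester. Epoxidation with mCPBA, directed by the free C6 hydroxyl on the conformer with C6–H eclipsing the alkene (A1,3 strain from the cis CH2O-silyl group), should deliver oxygen syn to the hydroxyl and give 16. PPTS then closes the lactone, and the fallback returns to the route at 17.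

Further compounds

F1 | step 18 | (4R,5S)-4-[(1R)-1-hydroxy-3-methylbut-3-enyl]-5-(Ox-PMB)oxolan-2-one | C=C(C)C[C@@H](O)[C@H]1CC(=O)O[C@@H]1[C@H]1O[C@]1(CO[Si](c1ccccc1)(c1ccccc1)C(C)(C)C)CCCOCc1ccc(OC)cc1
F2 | step 18 | TES ether of F1 | C=C(C)C[C@@H](O[Si](CC)(CC)CC)[C@H]1CC(=O)O[C@@H]1[C@H]1O[C@]1(CO[Si](c1ccccc1)(c1ccccc1)C(C)(C)C)CCCOCc1ccc(OC)cc1
F3 | step 18 | primary alcohol from F2 (Ox-OH chain) | C=C(C)C[C@@H](O[Si](CC)(CC)CC)[C@H]1CC(=O)O[C@@H]1[C@H]1O[C@]1(CO[Si](c1ccccc1)(c1ccccc1)C(C)(C)C)CCCO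
F4 | step 18 | aldehyde from F3 (Ox-CHO chain) | C=C(C)C[C@@H](O[Si](CC)(CC)CC)[C@H]1CC(=O)O[C@@H]1[C@H]1O[C@]1(CO[Si](c1ccccc1)(c1ccccc1)C(C)(C)C)CCC=O
F5 | step 18 | diene from F4 (but-3-enyl chain on the oxirane, methallyl group at C8) | C=C(C)C[C@@H](O[Si](CC)(CC)CC)[C@H]1CC(=O)O[C@@H]1[C@H]1O[C@]1(CO[Si](c1ccccc1)(c1ccccc1)C(C)(C)C)CCC=C
F6 | step 10 | (8S)-epimer of 20 | C=CC[C@H](O)[C@H]1CC(=O)O[C@@H]1[C@H]1O[C@]1(CO[Si](c1ccccc1)(c1ccccc1)C(C)(C)C)CCCOCc1ccc(OC)cc1
F7 | step 10 | (8R)-chloroacetate of 20 | C=CC[C@@H](OC(=O)CCl)[C@H]1CC(=O)O[C@@H]1[C@H]1O[C@]1(CO[Si](c1ccccc1)(c1ccccc1)C(C)(C)C)CCCOCc1ccc(OC)cc1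
F8 | step 7 | (Z)-4-(TBDPS-oxy)-3-[3-(PMB-oxy)propyl]but-2-enal | O=C/C=C(\CO[Si](c1ccccc1)(c1ccccc1)C(C)(C)C)CCCOCc1ccc(OC)cc1
F9 | step 7 | syn-aldol adduct of 14 and F8 (open hydroxy ester, C4=C5 alkene in place of the oxirane of 16) | COC(=O)C[C@H](C(=O)N1[C@@H](Cc2ccccc2)COC1=O)[C@H](O)/C=C(\CO[Si](c1ccccc1)(c1ccccc1)C(C)(C)C)CCCOCc1ccc(OC)cc1
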